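The bicyclo[3.2.1]octane core is disconnected at C8–C1 and C3–C4 (locants of the bicyclic skeleton). This exposes a methylmalonyl unit (C4, C5, C8) on the carbinol-bearing carbon C6 and a methyl ketone whose carbonyl C2 is flanked by C1 and C3. The key step is a double Claisen cascade of a γ-lactone tert-butyl ester: the enolate at prenylated C1 attacks the lactone carbonyl (C8), which closes the cyclopentanone ring C1–C7–C6–C5–C8 and releases the tertiary alkoxide of the 2-hydroxypropan-2-yl group; C3 then attacks the ester (C4) and closes the six-membered ring. The precursor comes from a cyclopropane-fused lactone by strain-release addition; C3 acylation ends the route.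

Key step: step 6

Remark: the target is read as the (1R,5R,6R) bicyclic enol with a (2R)-2-methylbutanoyl group. Enolised 1,3-dicarbonyl compounds are written as one tautomer. (2R)-2-Methylbutanoic acid is assumed to be purchasable as the single enantiomer.

Step 1
Reactants: 1 3-methylbut-2-en-1-ol
Product: 3 [(2R)-3,3-dimethyloxiran-2-yl]methyl 4-methylbenzenesulfonate, via (R)-3,3-dimethyloxiranemethanol 2 (not isolated)
Conditions: Ti(OiPr)4 (10 mol %), D-(−)-diethyl tartrate (12 mol %), t-BuOOH, 4 Å MS, CH2Cl2, −20 °C; then P(OMe)3; Et3N, DMAP (cat.), TsCl, −10 °C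
Reagents that add atoms: tert-butyl hydroperoxide CC(C)(C)OO; 4-methylbenzenesulfonyl chloride Cc1ccc(cc1)S(Cl)(=O)=O
Why: Sharpless asymmetric epoxidation of the primary allylic alcohol, in which the D-(−)-tartrate titanium complex should deliver oxygen to the alkene face that gives the (R)-epoxide (the only reagent-controlled stereocenter of the route), followed by sulfonylation in the same flask so that the water-soluble epoxy alcohol need not be isolated.

Step 2
Reactants: 3 [(2R)-3,3-dimethyloxiran-2-yl]methyl 4-methylbenzenesulfonate; 4 di-tert-butyl propanedioate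
Product: 7 tert-butyl (1S,5R)-4,4-dimethyl-2-oxo-3-oxabicyclo[3.1.0]hexane-1-carboxylate, via epoxy malonate 5 (not isolated), via cyclopropylcarbinol alkoxide 6 (not isolated)
Conditions: NaH (2.2 equiv), THF–DMF, 0 → 65 °C; aq. NH4Cl
Reagents that add atoms: none
Why: Malonic ester alkylation at the primary sulfonate, 3-exo-tet opening of the epoxide by the malonate anion with inversion at the secondary carbon and lactonisation of the tertiary alkoxide onto the cis ester, the known glycidyl-electrophile route to 2-oxo-3-oxabicyclo[3.1.0]hexane-1-carboxylates, so the epoxide carbon fixes both ring-fusion centers.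

Step 3
Reactants: 8 prop-2-en-1-yl 3-oxobutanoate; 9 1-bromo-3-methylbut-2-ene
Product: 10 prop-2-en-1-yl 2-acetyl-5-methylhex-4-enoate (racemic)
Conditions: K2CO3, acetone, reflux
Reagents that add atoms: none
Why: Acetoacetic ester C-alkylation with an allylic bromide, which gives a nucleophile that keeps no acidic C–H after it has reacted in step 4; its stereocenter is racemic and is erased later.

Step 4
Reactants: 7 tert-butyl (1S,5R)-4,4-dimethyl-2-oxo-3-oxabicyclo[3.1.0]hexane-1-carboxylate; 10 prop-2-en-1-yl 2-acetyl-5-methylhex-4-enoate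
Product: 12 tert-butyl (3R,4R)-4-{2-acetyl-5-methyl-2-[(prop-2-en-1-yloxy)carbonyl]hex-4-en-1-yl}-3,5,5-trimethyl-2-oxooxolane-3-carboxylate (both epimers at the side-chain quaternary carbon), via lactone enolate 11 (not isolated)
Conditions: Cs2CO3 (1.2 equiv), DMSO, 70 °C; then MeI, 20 °C
Reagents that add atoms: iodomethane CI
Why: Homoconjugate (homo-Michael) addition of the β-keto ester enolate to the doubly activated cyclopropane at its CH2 carbon, which leaves the configured lactone β-carbon untouched and gives a lactone ester enolate as the only carbanion, and this is methylated anti to the bulky β-side chain, so that methyl is trans and the tert-butyl ester cis to the side chain at the new quaternary center.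

Step 5
Reactants: 12 tert-butyl (3R,4R)-4-{2-acetyl-5-methyl-2-[(prop-2-en-1-yloxy)carbonyl]hex-4-en-1-yl}-3,5,5-trimethyl-2-oxooxolane-3-carboxylate
Product: 14 tert-butyl (3R,4R)-4-(2-acetyl-5-methylhex-4-en-1-yl)-3,5,5-trimethyl-2-oxooxolane-3-carboxylate (both epimers at the side-chain CH), via β-keto acid 13 (not isolated)
Conditions: Pd(OAc)2 (3 mol %), PPh3 (12 mol %), HCO2H, Et3N, THF, 25 → 45 °C
Reagents that add atoms: none
Why: Tsuji palladium-catalysed deallylation of the allyl β-keto ester with formate as hydride source, after which the β-keto acid loses CO2; lactone, tert-butyl ester and prenyl alkene should be inert, and the new side-chain CH forms as both epimers, which converge in step 6 because this carbon is enolised there.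

Step 6
Reactants: 14 tert-butyl (3R,4R)-4-(2-acetyl-5-methylhex-4-en-1-yl)-3,5,5-trimethyl-2-oxooxolane-3-carboxylate
Product: 16 (1S,5R,6R)-4-hydroxy-6-(2-hydroxypropan-2-yl)-5-methyl-1-(3-methylbut-2-en-1-yl)bicyclo[3.2.1]oct-3-ene-2,8-dione, via cyclopentanone alkoxide 15 (not isolated)
Conditions: KH (2.5 equiv), THF, 0 → 50 °C; then 1 M HCl
Reagents that add atoms: none
Why: KH deprotonates the methyl ketone reversibly, and the enolate at the prenyl-bearing carbon (future C1) adds to the lactone carbonyl (future C8) in a 5-exo-trig acyl substitution through a 2-oxabicyclo[2.2.1]heptane tetrahedral intermediate whose collapse closes the cyclopentanone and expels the tertiary alkoxide; proton transfer then gives the methyl-ketone enolate (future C3), which attacks the tert-butyl ester (future C4) in a 6-exo-trig closure, and the potassium enolate of the β-diketone is the thermodynamic sink. The closest known reaction types are the Claisen acylation of ketone enolates by lactones and the Dieckmann-type closure of a ring-bound methyl ketone onto a ring ester that is used to build bicyclic acylphloroglucinol triones. The new quaternary stereocenter C1 is controlled by the bridge: only the epimer of 15 with acetyl cis to the ester can close, and the other should return to 14 by retro-Claisen attack of the same alkoxide. C5 and C6 are carried over from 14, and because the lactone carbonyl (cis to the carbinol carbon) becomes the bridging ketone while the ester (cis to the side chain) becomes C4, the 2-hydroxypropan-2-yl group ends exo, trans to the three-carbon bridge. The step needs the first enolate to choose the lactone and not the ester, which would lead to the C6-epimeric series; the hindered tert-butyl ester, which resists the tetrasubstituted enolate but not the unhindered methylene enolate, should secure this. KH is used so that no nucleophilic alkoxide is present that could open the lactone and make the two carboxyl groups on C5 equivalent.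

Step 7
Reactants: 16 (1S,5R,6R)-4-hydroxy-6-(2-hydroxypropan-2-yl)-5-methyl-1-(3-methylbut-2-en-1-yl)bicyclo[3.2.1]oct-3-ene-2,8-dione; 17 (2R)-2-methylbutanoic acid
Product: 19 (1R,5R,6R)-4-hydroxy-6-(2-hydroxypropan-2-yl)-5-methyl-3-[(2R)-2-methylbutanoyl]-1-(3-methylbut-2-en-1-yl)bicyclo[3.2.1]oct-3-ene-2,8-dione, via enol ester 18 (not isolated)
Conditions: DCC (1.3 equiv), DMAP (0.3 equiv), CH2Cl2, 0 → 20 °C
Reagents that add atoms: none
Why: Carbodiimide esterification of the enol followed by DMAP-mediated 1,3 O-to-C acyl shift, the standard entry to 2-acyl cyclic 1,3-diones; the hindered tertiary alcohol should not compete and the mild conditions should leave the α-stereocenter of the acyl group untouched.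

Compound list
1 | 3-methylbut-2-en-1-ol | CC(C)=CCO | starting material
2 | [(2R)-3,3-dimethyloxiran-2-yl]methanol | CC1(C)O[C@@H]1CO | intermediate
3 | [(2R)-3,3-dimethyloxiran-2-yl]methyl 4-methylbenzenesulfonate | CC1(C)O[C@@H]1COS(=O)(=O)c1ccc(C)cc1 | intermediate
4 | di-tert-butyl propanedioate | CC(C)(C)OC(=O)CC(=O)OC(C)(C)C | starting material
5 | di-tert-butyl 2-{[(2R)-3,3-dimethyloxiran-2-yl]methyl}propanedioate | CC1(C)O[C@@H]1CC(C(=O)OC(C)(C)C)C(=O)OC(C)(C)C | intermediate
6 | sodium alkoxide of di-tert-butyl (2R)-2-(2-hydroxypropan-2-yl)cyclopropane-1,1-dicarboxylate | [Na+].CC(C)([O-])[C@@H]1CC1(C(=O)OC(C)(C)C)C(=O)OC(C)(C)C | intermediate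
7 | tert-butyl (1S,5R)-4,4-dimethyl-2-oxo-3-oxabicyclo[3.1.0]hexane-1-carboxylate | O=C1OC(C)(C)[C@@H]2C[C@]12C(=O)OC(C)(C)C | intermediate
8 | prop-2-en-1-yl 3-oxobutanoate | CC(=O)CC(=O)OCC=C | starting material
9 | 1-bromo-3-methylbut-2-ene | CC(C)=CCBr | starting material
10 | prop-2-en-1-yl 2-acetyl-5-methylhex-4-enoate (racemic) | CC(=O)C(CC=C(C)C)C(=O)OCC=C | intermediate
11 | caesium enolate of tert-butyl (4R)-4-{2-acetyl-5-methyl-2-[(prop-2-en-1-yloxy)carbonyl]hex-4-en-1-yl}-5,5-dimethyl-2-oxooxolane-3-carboxylate | [Cs+].CC(=O)C(CC=C(C)C)(C(=O)OCC=C)C[C@H]1C(C)(C)OC(=O)[C-]1C(=O)OC(C)(C)C | intermediate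
12 | tert-butyl (3R,4R)-4-{2-acetyl-5-methyl-2-[(prop-2-en-1-yloxy)carbonyl]hex-4-en-1-yl}-3,5,5-trimethyl-2-oxooxolane-3-carboxylate (side-chain epimers) | CC(=O)C(CC=C(C)C)(C(=O)OCC=C)C[C@H]1C(C)(C)OC(=O)[C@@]1(C)C(=O)OC(C)(C)C | intermediate
13 | 2-acetyl-2-{[(3R,4R)-4-(tert-butoxycarbonyl)-2,2,4-trimethyl-5-oxooxolan-3-yl]methyl}-5-methylhex-4-enoic acid (side-chain epimers) | CC(=O)C(CC=C(C)C)(C(O)=O)C[C@H]1C(C)(C)OC(=O)[C@@]1(C)C(=O)OC(C)(C)C | intermediate
14 | tert-butyl (3R,4R)-4-(2-acetyl-5-methylhex-4-en-1-yl)-3,5,5-trimethyl-2-oxooxolane-3-carboxylate (side-chain epimers) | CC(=O)C(CC=C(C)C)C[C@H]1C(C)(C)OC(=O)[C@@]1(C)C(=O)OC(C)(C)C | intermediate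
15 | potassium alkoxide of tert-butyl (1S,3S,5R)-3-acetyl-5-(2-hydroxypropan-2-yl)-1-methyl-3-(3-methylbut-2-en-1-yl)-2-oxocyclopentane-1-carboxylate | [K+].CC(=O)[C@]1(CC=C(C)C)C[C@@H](C(C)(C)[O-])[C@](C)(C(=O)OC(C)(C)C)C1=O | intermediate
16 | (1S,5R,6R)-4-hydroxy-6-(2-hydroxypropan-2-yl)-5-methyl-1-(3-methylbut-2-en-1-yl)bicyclo[3.2.1]oct-3-ene-2,8-dione | O=C1C=C(O)[C@]2(C)C(=O)[C@@]1(CC=C(C)C)C[C@H]2C(C)(C)O | intermediate
17 | (2R)-2-methylbutanoic acid | CC[C@@H](C)C(O)=O | starting material
18 | enol (2R)-2-methylbutanoate of 16, acylated at the C4 oxygen | O=C1C=C(OC(=O)[C@H](C)CC)[C@]2(C)C(=O)[C@@]1(CC=C(C)C)C[C@H]2C(C)(C)O | intermediate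
19 | (1R,5R,6R)-4-hydroxy-6-(2-hydroxypropan-2-yl)-5-methyl-3-[(2R)-2-methylbutanoyl]-1-(3-methylbut-2-en-1-yl)bicyclo[3.2.1]oct-3-ene-2,8-dione | CC[C@@H](C)C(=O)C1=C(O)[C@]2(C)C(=O)[C@@](CC=C(C)C)(C[C@H]2C(C)(C)O)C1=O | target

Total step count: 7. Longest linear sequence: 6 steps (1, 2, 4, 5, 6, 7); step 3 is a one-step side branch.

Steps most likely to fail

Step 6 (key step). The first enolate may attack the tert-butyl ester instead of the lactone carbonyl, which would lead to the C6-epimeric series. The first closure is also reversible and the second closure onto the hindered ester may be slow, so retro-Claisen cleavage could drain the material. The fallback sets out from 14 and comes back at 16. It opens the lactone beforehand, so that both closures become ordinary ester Dieckmann closures told apart by ester reactivity. LiOH in THF–H2O should saponify the lactone, and methylation of the lithium carboxylate in the same flask (MeI, DMF) should give the hydroxy methyl tert-butyl diester F1. Et3SiOTf with 2,6-lutidine should then give the triethylsilyl ether F2. KH in THF should close the five-membered ring at the methyl ester and the six-membered ring at the tert-butyl ester, which gives the silylated trione F3. Bu4NF in THF should return 16.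

Step 4. Ring-opening of the cyclopropane by the fully substituted carbanion may be sluggish, with O-alkylation or decomposition on prolonged heating. The fallback sets out from 7 and comes back at 12. LiI (cat.) with MeI in THF at 50 °C should open the cyclopropane reversibly with iodide and capture the enolate by methylation anti to the side chain, a net addition of methyl and iodine across the activated bond, to give the iodomethyl lactone F4. The less hindered potassium enolate of 8 should then be alkylated with F4 (K2CO3, DMF, 60 °C) to give the β-keto ester F5. Its only acidic C–H should be prenylated with 9 (K2CO3, acetone, reflux) to give 12.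

Step 2. Lactonisation of the tertiary alkoxide onto a tert-butyl ester may stop short, or the epoxide may be opened before the sulfonate is displaced. The fallback sets out from 3 and comes back at 7. Dimethyl malonate and NaH in THF should give the methyl ester lactone F6, since closure onto a methyl ester is easy. LiOH in THF–H2O followed by acidification should give the lactone acid F7; the lactone recloses because the carbinol and one carboxyl group are held cis on the cyclopropane. Boc2O, DMAP and t-BuOH should then give 7.

Further compounds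
F1 | step 6 | 1-tert-butyl 3-methyl (2S)-2-[(3R)-5-acetyl-2-hydroxy-2,8-dimethylnon-7-en-3-yl]-2-methylpropanedioate | CC(=O)C(CC=C(C)C)C[C@@H](C(C)(C)O)[C@@](C)(C(=O)OC)C(=O)OC(C)(C)C
F2 | step 6 | triethylsilyl ether of F1 | CC(=O)C(CC=C(C)C)C[C@@H](C(C)(C)O[Si](CC)(CC)CC)[C@@](C)(C(=O)OC)C(=O)OC(C)(C)C
F3 | step 6 | (1S,5R,6R)-4-hydroxy-5-methyl-1-(3-methylbut-2-en-1-yl)-6-{2-[(triethylsilyl)oxy]propan-2-yl}bicyclo[3.2.1]oct-3-ene-2,8-dione | O=C1C=C(O)[C@]2(C)C(=O)[C@@]1(CC=C(C)C)C[C@H]2C(C)(C)O[Si](CC)(CC)CC
F4 | step 4 | tert-butyl (3R,4R)-4-(iodomethyl)-3,5,5-trimethyl-2-oxooxolane-3-carboxylate | IC[C@H]1C(C)(C)OC(=O)[C@@]1(C)C(=O)OC(C)(C)C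
F5 | step 4 | tert-butyl (3R,4R)-3,5,5-trimethyl-2-oxo-4-{3-oxo-2-[(prop-2-en-1-yloxy)carbonyl]butyl}oxolane-3-carboxylate | CC(=O)C(C(=O)OCC=C)C[C@H]1C(C)(C)OC(=O)[C@@]1(C)C(=O)OC(C)(C)C
F6 | step 2 | methyl (1S,5R)-4,4-dimethyl-2-oxo-3-oxabicyclo[3.1.0]hexane-1-carboxylate | O=C1OC(C)(C)[C@@H]2C[C@]12C(=O)OC
F7 | step 2 | (1S,5R)-4,4-dimethyl-2-oxo-3-oxabicyclo[3.1.0]hexane-1-carboxylic acid | O=C1OC(C)(C)[C@@H]2C[C@]12C(O)=O
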